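Numbers refer to the compound list after the steps; ring A is the methyl benzoate ring, ring B the free benzoic acid ring.

## Analysis of the target

Target 21 is a diaryl ether of two benzoic acid units and has no stereocentre; the ether axis is not expected to be configurationally stable, so nothing stereochemical has to be set. Ring A is a methyl benzoate (C1) with the ether oxygen on C2, methoxy on C3, chlorine on C4, a free hydroxyl on C5 and its only hydrogen on C6. Ring B is a free benzoic acid (C1) with the ether oxygen on C2, methyl on C4 and hydroxyl on C6. The sensitive groups are the 2,6-dioxygenated benzoic acid of ring B, which decarboxylates with acid and heat, the methyl ester, which must stay distinct from the free acid, the oxidisable hydroquinone monoether pattern of ring A, and the aryl chloride, which speaks against hydrogenolytic deprotection. The synthesis is hard first because the ether oxygen lies between the ester and the methoxy group on ring A and next to the carboxyl on ring B, so that any intermolecular arylation meets three ortho substituents. It is hard also because ring A is pentasubstituted, with chlorine wedged between two oxygens and a 1,2,4-trioxygenation that electrophilic substitution does not deliver cleanly. The plan rests on ring B being a salicylate: C5, C6 (with OH) and C1 (with the carboxyl) are the three carbons of an acetoacetate, and C2 (with the ether oxygen), C3 and C4 (with methyl) are a butenone 1,3-dielectrophile. Ring B can therefore be grown on the ring A oxygen instead of being coupled to it.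

## Retrosynthetic reasoning

**21 from 20.** No skeletal bond is cut in the last operation; it only unmasks the ring B acid and the ring A C5 hydroxyl of 20. The acid is carried as an allyl ester and the phenol as an acetate, because both can be removed at room temperature under neutral, non-reductive conditions that leave the methyl ester and the aryl chloride alone. Hydrogenolysis is avoided because of the chloride and strong acid because of the decarboxylation-prone acid.

**20 from 14 and 18.** Ring B is cut at C1–C2 and C4–C5. This cut leaves the ether oxygen on an sp2 carbon at the acid chloride oxidation level in enone 14, not on an arene, and makes the other half the three-carbon bis-nucleophile 18. The forward reaction has to send the diene terminus to the ketone of 14, through adduct 19, send the central carbon to the chloro carbon, and expel chloride while keeping the aryloxy group. Aromatisation then follows by dehydration, without an oxidant. A cut at the aryl–oxygen bond of an intact ring B was not chosen because of the three ortho substituents.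

**18 from 15 through 16 and 17.** The diene is the doubly O-silylated form of allyl acetoacetate 15. The first silyl group is put on the enol to give 16, the second on the ester dienolate 17. Because 18 is an allyl silyl ketene acetal, it has to be made and used cold.

**14 from 9 and 13; 13 from 10 and 11 through 12.** The hindered C–O bond is made by addition–elimination of phenol 9 on the vinylogous acid chloride 13, which is mechanistically an O-acylation and not an arylation. Enone 13 comes from acylation of alkene 11 with acid chloride 10 and dehydrochlorination of 12.

**9 from 8; 8 from 6 through 7.** The two hydroxyls of hydroquinone 8 differ sharply: the C2 hydroxyl is chelated to the ester and flanked on both sides, the C5 hydroxyl is not. Acetylation should therefore stop at 9 and leave the C2 hydroxyl free for the ether. The C2 oxygen is para to the C5 hydroxyl, exactly where a phenol with a free para position is oxidised to a para-quinone, so 8 comes from phenol 6 through quinone 7 and reduction.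

**6 from 5, 4, 3 and 1 through 2.** Esterification of 5 gives 6. Acid 5 comes from the symmetric dimethyl ether 4 by removal of one methyl group, where either methyl gives the same product. Acid 4 comes from benzylic oxidation of 3. The chlorine of 3 is introduced by lithiation of 1 between its two methoxy groups, giving 2, and chlorination. Electrophilic chlorination of a 3,5-dioxygenated ring was not used, because the position between the oxygens competes with the two positions ortho and para to them, whereas the lithiation has only one outcome.

## Alternatives that were turned down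

Alternative 1: Aryne, phenoxide and carbon dioxide on ring B. Ring B is cut at O–C2 and at C1–carboxyl, two bonds on adjacent carbons, which leads back to an aryne. In the forward key step a fluoride source releases the aryne from silyl triflate A2, the caesium salt of ring A phenol A3 adds at the aryne carbon meta to the protected oxygen, and the aryl anion formed next to that oxygen takes up carbon dioxide A4 to give acid A1.

- For: it is highly convergent; both rings arrive as arenes and the ether and the carboxyl are set in one operation. The regiochemistry of addition to a 3-alkoxyaryne is dependable, and on this point it is stronger than the chosen route.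
- Against: the nucleophile is a di-ortho-substituted phenoxide, which must beat its own carbonate formation, and the aryl anion must take A4 and not a proton.
- Against: ring A cannot carry its ester through the step, since the aryl anion would close onto it. A3 therefore carries a silyloxymethyl group, which the fluoride threatens.
- Against: afterwards that carbon must be oxidised and esterified while the ring B acid is masked orthogonally, and two acetals must be removed with acid from a decarboxylation-prone acid, about five further steps; A2 and A3 each need several steps as well.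
- Comparison: the chosen route makes the ether bond on a vinylogous acid chloride, keeps the ring A ester from the start and ends one step after the key step. It pays for this with a less precedented key step.

Alternative 2: Ring A as a cyclohexane-1,3-dione, aromatised late. Ring A is cut at C1–C6 and at C4–C5, back to a non-aromatic dione. In the forward key step, with an alkoxide base, aryloxymalonate A6 adds to oxo-enoate A7 at the carbon beta to the ketone, and the methyl ketone enolate then closes onto one malonate ester in a Claisen condensation to give dione A5 as diastereomers.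

- For: the ether oxygen enters as an alkyl aryl ether on a malonate, so no hindered arylation is needed. The chlorine can later go to the carbon between the two carbonyls, which has no regiochemical rival; this is stronger than the chosen route, which needs an organolithium step for the chlorine.
- Against: A5 is far from the target. The extra ester on the ether-bearing carbon must be removed and the ring chlorinated and dehydrogenated.
- Against: of the two resulting hydroxyls only the more hindered one at C3 may be methylated, which forces a protection detour.
- Against: the key step joins a hindered tertiary carbanion under reversible conditions, and ring B ends with acid-labile groups that have to be removed from a decarboxylation-prone acid.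
- Comparison: the chosen route aromatises within the annulation without an oxidant and offers a one-step end-game in place of the cleaner chlorination.

Alternative 3: Ring A by vinylketene and ynol ether benzannulation. Ring A is cut into a four-carbon vinylketene and a two-carbon alkyne. In the forward key step an amine base turns acid chloride A9 into an aryloxy(vinyl)ketene. This adds (2+2) to ynol ether A10 (new bonds C4–C5 and C2–C3), opens by 4-pi electrocyclisation (the old C2–C5 bond breaks) and closes by 6-pi electrocyclisation (C5–C6) to phenol A8 , which carries silicon on C4.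

- For: every substituent of ring A is placed by the connectivity of two small fragments, with no oxidation or metalation of an arene. This is stronger than the chosen route on ring A regiocontrol.
- Against: the ketene from A9 is electron-poor and carries an acrylate unit, so dimerisation and amine addition compete.
- Against: A9 itself needs several steps, and A10 is volatile and hydrolytically labile.
- Against: silicon must then be exchanged for chlorine in the presence of the electron-rich ring B and an open ortho position on ring A, and the final deprotection is again acidic.
- Comparison: the chosen route uses cheap partners, has the chlorine fixed from the first step and a mild one-step end-game. It offers simplicity in place of the fuller regiocontrol of this alternative.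

Key step: step 11

Remark on the chemistry: enone 14 is expected as a mixture of alkene isomers and adduct 19 as a racemate; both elements are erased when ring B aromatises, so neither is controlled.

## Route

Step 1
Reactants: 1 1,3-dimethoxy-5-methylbenzene
Product: 3 2-chloro-1,3-dimethoxy-5-methylbenzene, via aryllithium 2 (not isolated)
Conditions: n-BuLi, THF, 0 °C → rt; C2Cl6, −78 °C → rt
Reagents that add atoms: hexachloroethane, ClC(Cl)(Cl)C(Cl)(Cl)Cl
Why: Directed ortho-metalation; the hydrogen between the two methoxy groups is the most acidic and doubly coordinated, so lithiation should occur only there, and C2Cl6 transfers chlorine cleanly to aryllithiums.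

Step 2
Reactants: 3 2-chloro-1,3-dimethoxy-5-methylbenzene
Product: 4 4-chloro-3,5-dimethoxybenzoic acid
Conditions: KMnO4, pyridine/H2O, reflux; aq. HCl
Reagents that add atoms: KMnO4 (potassium permanganate), [K+].[O-][Mn](=O)(=O)=O; water, O
Why: Benzylic oxidation of an aryl methyl group by permanganate; the ring has no free phenol and the ethers and the chloride are inert under these basic conditions.

Step 3
Reactants: 4 4-chloro-3,5-dimethoxybenzoic acid
Product: 5 4-chloro-3-hydroxy-5-methoxybenzoic acid
Conditions: NaSEt (excess), DMF, 120 °C; aq. HCl
Reagents that add atoms: none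
Why: SN2 demethylation of an aryl methyl ether by thiolate; the two methoxy groups are equivalent, and after the first cleavage the substrate is a carboxylate phenoxide dianion whose second ether is a far poorer leaving group, so the reaction should stop at the monophenol.

Step 4
Reactants: 5 4-chloro-3-hydroxy-5-methoxybenzoic acid
Product: 6 methyl 4-chloro-3-hydroxy-5-methoxybenzoate
Conditions: MeOH, H2SO4 (cat.), reflux
Reagents that add atoms: methanol, CO
Why: Fischer esterification; the phenol is not alkylated under acid catalysis.

Step 5
Reactants: 6 methyl 4-chloro-3-hydroxy-5-methoxybenzoate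
Product: 8 methyl 4-chloro-2,5-dihydroxy-3-methoxybenzoate, via quinone 7 (not isolated)
Conditions: (KSO3)2NO, KH2PO4, H2O/acetone, rt; then Na2S2O4, H2O/EtOAc, rt
Reagents that add atoms: (KSO3)2NO (potassium nitrosodisulfonate), [K+].[K+].[O]N(S(=O)(=O)[O-])S(=O)(=O)[O-]
Why: Teuber oxidation; the phenoxyl radical couples with a second nitroxyl radical at the free para carbon and loss of imidodisulfonate gives para-quinone 7, and immediate dithionite reduction should give the hydroquinone before the electrophilic quinone can add nucleophiles.

Step 6
Reactants: 8 methyl 4-chloro-2,5-dihydroxy-3-methoxybenzoate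
Product: 9 methyl 5-acetoxy-4-chloro-2-hydroxy-3-methoxybenzoate
Conditions: Ac2O (1 equiv), pyridine, CH2Cl2, −20 → 0 °C
Reagents that add atoms: acetic anhydride, CC(=O)OC(C)=O
Why: Selective O-acylation; the C2 hydroxyl is hydrogen-bonded to the ester carbonyl and flanked on both sides, whereas the C5 hydroxyl is free and has an open ortho position, so the acetyl group should go to C5.

Step 7
Reactants: 10 acetyl chloride; 11 1,1-dichloroethene
Product: 13 4,4-dichlorobut-3-en-2-one, via trichloro ketone 12 (not isolated)
Conditions: AlCl3, CH2Cl2, 0 °C → rt; ice/aq. HCl; then Et3N, Et2O, 0 °C; distil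
Reagents that add atoms: none
Why: Friedel–Crafts-type acylation of an alkene; the acylium ion adds to the CH2 terminus and the dichlorocarbenium ion takes up chloride to give 12, which loses HCl by an E1cB elimination to the conjugated enone.

Step 8
Reactants: 9 methyl 5-acetoxy-4-chloro-2-hydroxy-3-methoxybenzoate; 13 4,4-dichlorobut-3-en-2-one
Product: 14 methyl 5-acetoxy-4-chloro-2-[(1-chloro-3-oxobut-1-en-1-yl)oxy]-3-methoxybenzoate
Conditions: Et3N, CH2Cl2, −20 → 0 °C (13 in excess)
Reagents that add atoms: none
Why: Nucleophilic vinylic substitution by addition–elimination on a vinylogous acid chloride, analogous to O-acylation of a phenol under amine base; once the donor aryloxy group is in place the second chloride is much less reactive and is shielded by ring A, so substitution should stop at one.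

Step 9
Reactants: 15 allyl acetoacetate
Product: 16 allyl 3-(trimethylsilyloxy)but-2-enoate
Conditions: Me3SiCl, Et3N, hexane, rt
Reagents that add atoms: chlorotrimethylsilane, C[Si](C)(C)Cl
Why: O-silylation of the enol of a β-keto ester under amine base, the standard first stage towards 1,3-bis(silyloxy)dienes.

Step 10
Reactants: 16 allyl 3-(trimethylsilyloxy)but-2-enoate
Product: 18 1-(allyloxy)-1,3-bis(trimethylsilyloxy)buta-1,3-diene, via lithium dienolate 17 (not isolated)
Conditions: LiN(i-Pr)2, THF, −78 °C; Me3SiCl, −78 → 0 °C; cold pentane, filtration and concentration at 0 °C; used at once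
Reagents that add atoms: chlorotrimethylsilane, C[Si](C)(C)Cl
Why: Deprotonation of the methyl group gives the ester dienolate, which is silylated on oxygen, and the allyl ester is not attacked by the hindered amide at −78 °C; because 18 is an allyl silyl ketene acetal it is kept at or below 0 °C and used directly, so that a (3,3)-sigmatropic shift of the allyl group does not set in.

Step 11
Reactants: 14 methyl 5-acetoxy-4-chloro-2-[(1-chloro-3-oxobut-1-en-1-yl)oxy]-3-methoxybenzoate; 18 1-(allyloxy)-1,3-bis(trimethylsilyloxy)buta-1,3-diene
Product: 20 allyl 2-[4-acetoxy-3-chloro-2-methoxy-6-(methoxycarbonyl)phenoxy]-6-hydroxy-4-methylbenzoate, via aldol adduct 19 (not isolated)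
Conditions: TiCl4, 4 Å molecular sieves, CH2Cl2, −78 → 20 °C; aq. HCl
Reagents that add atoms: none
Why: Proposed new method: TiCl4 binds the ketone oxygen of 14, and the terminal carbon of diene 18, its most nucleophilic site, adds to that carbonyl as in a Mukaiyama aldol reaction to give the titanium alkoxide of 19 (C4–C5 of ring B). Ionisation of this tertiary allylic C–O bond, helped by the aryloxy lone pair, gives an allyl cation whose chloro(aryloxy) terminus is attacked by the central carbon of the β-keto ester enolate (C1–C2); an equivalent path is dehydration to the trienol and 6-pi electrocyclisation. Ring B thus closes in a six-membered 6-endo mode, a vinylogous addition–elimination, and loss of HCl with enolisation gives the arene; the carbinol centre of 19 is destroyed and the product has no stereocentre. The closest known reaction type is the TiCl4-mediated (3+3) cyclocondensation of 1,3-bis(silyloxy)-1,3-dienes with 3-alkoxy, 3-silyloxy and 3,3-bis(methylthio) enones to salicylates; a 3-chloro-3-aryloxy enone has not been used. Two selectivities are needed. The diene terminus must choose the ketone over the chloro carbon: that carbon is fully substituted, shielded by the di-ortho-substituted ring A and is a push–pull ketene acetal carbon, the situation in which oxo ketene dithioacetals are attacked at the carbonyl, whereas the methyl ketone is unhindered and directly activated by titanium. Chloride and not aryloxide must leave on aromatisation: chloride is the better leaving group and its departure is assisted by the aryloxy oxygen and the Lewis acid, while loss of aryloxide would need assistance from chlorine.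

Step 12
Reactants: 20 allyl 2-[4-acetoxy-3-chloro-2-methoxy-6-(methoxycarbonyl)phenoxy]-6-hydroxy-4-methylbenzoate
Product: 21 2-[3-chloro-4-hydroxy-2-methoxy-6-(methoxycarbonyl)phenoxy]-6-hydroxy-4-methylbenzoic acid
Conditions: Pd(PPh3)4 (cat.), pyrrolidine (excess), THF, 0 °C → rt; aq. citric acid
Reagents that add atoms: none
Why: Tsuji–Trost deallylation; zerovalent palladium ionises the allyl ester and pyrrolidine captures the allyl fragment, and the same amine cleaves the aryl acetate by aminolysis, while the hindered methyl benzoate should be inert at room temperature and the acid is freed without heat or strong acid, so decarboxylation is avoided.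

## Compound list

1 | 1,3-dimethoxy-5-methylbenzene (3,5-dimethoxytoluene) | COc1cc(C)cc(OC)c1 | starting material
2 | (2,6-dimethoxy-4-methylphenyl)lithium | [Li]c1c(OC)cc(C)cc1OC | intermediate (not isolated)
3 | 2-chloro-1,3-dimethoxy-5-methylbenzene | COc1cc(C)cc(OC)c1Cl | intermediate
4 | 4-chloro-3,5-dimethoxybenzoic acid | COc1cc(C(=O)O)cc(OC)c1Cl | intermediate
5 | 4-chloro-3-hydroxy-5-methoxybenzoic acid | COc1cc(C(=O)O)cc(O)c1Cl | intermediate
6 | methyl 4-chloro-3-hydroxy-5-methoxybenzoate | COC(=O)c1cc(O)c(Cl)c(OC)c1 | intermediate
7 | methyl 4-chloro-5-methoxy-3,6-dioxocyclohexa-1,4-diene-1-carboxylate | COC(=O)C1=CC(=O)C(Cl)=C(OC)C1=O | intermediate (not isolated)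
8 | methyl 4-chloro-2,5-dihydroxy-3-methoxybenzoate | COC(=O)c1cc(O)c(Cl)c(OC)c1O | intermediate
9 | methyl 5-acetoxy-4-chloro-2-hydroxy-3-methoxybenzoate | COC(=O)c1cc(OC(C)=O)c(Cl)c(OC)c1O | intermediate
10 | acetyl chloride | CC(=O)Cl | starting material
11 | 1,1-dichloroethene | C=C(Cl)Cl | starting material
12 | 4,4,4-trichlorobutan-2-one | CC(=O)CC(Cl)(Cl)Cl | intermediate (not isolated)
13 | 4,4-dichlorobut-3-en-2-one | CC(=O)C=C(Cl)Cl | intermediate
14 | methyl 5-acetoxy-4-chloro-2-[(1-chloro-3-oxobut-1-en-1-yl)oxy]-3-methoxybenzoate (mixture of alkene isomers) | CC(=O)C=C(Cl)Oc1c(OC)c(Cl)c(OC(C)=O)cc1C(=O)OC | intermediate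
15 | allyl acetoacetate (prop-2-enyl 3-oxobutanoate) | CC(=O)CC(=O)OCC=C | starting material
16 | allyl 3-(trimethylsilyloxy)but-2-enoate | C=CCOC(=O)C=C(C)O[Si](C)(C)C | intermediate
17 | lithium dienolate of 16 (lithium 1-(allyloxy)-3-(trimethylsilyloxy)buta-1,3-dien-1-olate) | [Li+].[O-]C(OCC=C)=CC(=C)O[Si](C)(C)C | intermediate (not isolated)
18 | 1-(allyloxy)-1,3-bis(trimethylsilyloxy)buta-1,3-diene | C=CCOC(O[Si](C)(C)C)=CC(=C)O[Si](C)(C)C | intermediate
19 | allyl 7-[4-acetoxy-3-chloro-2-methoxy-6-(methoxycarbonyl)phenoxy]-7-chloro-5-hydroxy-5-methyl-3-oxohept-6-enoate (racemic; present as its titanium alkoxide) | C=CCOC(=O)CC(=O)CC(C)(O)C=C(Cl)Oc1c(OC)c(Cl)c(OC(C)=O)cc1C(=O)OC | intermediate (not isolated)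
20 | allyl 2-[4-acetoxy-3-chloro-2-methoxy-6-(methoxycarbonyl)phenoxy]-6-hydroxy-4-methylbenzoate | C=CCOC(=O)c1c(O)cc(C)cc1Oc1c(OC)c(Cl)c(OC(C)=O)cc1C(=O)OC | intermediate
21 | 2-[3-chloro-4-hydroxy-2-methoxy-6-(methoxycarbonyl)phenoxy]-6-hydroxy-4-methylbenzoic acid | COC(=O)c1cc(O)c(Cl)c(OC)c1Oc1cc(C)cc(O)c1C(=O)O | target

## Step count and least certain steps

Total: 12 steps. Longest linear sequence: 9 steps (steps 1 to 6, 8, 11 and 12). Step 7 and steps 9 and 10 are side branches.

**Step 11 (key step).** The most likely failure is reversed regiochemistry. The diene terminus may attack the chloro(aryloxy) carbon in a vinylic substitution and the central carbon may then condense with the ketone, which would place the aryloxy group para and the methyl group ortho to the ester. This is the normal order of events with simple 3-alkoxy enones, and only the substitution and push–pull character of that carbon argue against it here. Abstraction of chloride from 14 by TiCl4, or loss of the aryloxy group in place of chloride, would also divert the reaction. The fallback builds the ether by SNAr on a ring B aldehyde; it sets out from hydroquinone 8 and returns at target 21. The free C5 hydroxyl of 8 would be allylated with allyl bromide and K2CO3 in acetone, the chelated C2 hydroxyl staying free, to give methyl 5-(allyloxy)-4-chloro-2-hydroxy-3-methoxybenzoate F1 as the ring A partner. Purchased 2,6-difluoro-4-methylbenzaldehyde F2 would be treated with allyl alcohol and NaH in THF, and displacement of one fluoride would give 2-(allyloxy)-6-fluoro-4-methylbenzaldehyde F3 as the ring B partner. K2CO3 in DMF at about 100 °C should then join F1 and F3 by SNAr ortho to the formyl group to give methyl 5-(allyloxy)-2-[3-(allyloxy)-2-formyl-5-methylphenoxy]-4-chloro-3-methoxybenzoate F4 as the diaryl ether. Pinnick oxidation of F4 (NaClO2, NaH2PO4, 2-methylbut-2-ene) would give 2-(allyloxy)-6-[4-(allyloxy)-3-chloro-2-methoxy-6-(methoxycarbonyl)phenoxy]-4-methylbenzoic acid F5 and Pd(PPh3)4 with pyrrolidine would remove both allyl ethers of F5 to give 21.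

**Step 8.** The risks are acetyl transfer between phenoxide molecules under base, hydrolysis of the chloro vinyl ether of 14 during isolation, and a second substitution on 13. The fallback replaces the base-labile acetate by a silyl ether, so that the phenoxide can be formed irreversibly; it sets out from 8 and returns at 21. i-Pr3SiCl and imidazole in DMF should silylate only the unchelated hydroxyl of 8 to give methyl 4-chloro-2-hydroxy-3-methoxy-5-(triisopropylsilyloxy)benzoate F6 as the protected phenol. NaH in THF would turn F6 into its sodium phenoxide, and 13 would then give methyl 4-chloro-2-[(1-chloro-3-oxobut-1-en-1-yl)oxy]-3-methoxy-5-(triisopropylsilyloxy)benzoate F7 as the enone. The conditions of step 11 applied to F7 and 18 would give allyl 2-[3-chloro-2-methoxy-6-(methoxycarbonyl)-4-(triisopropylsilyloxy)phenoxy]-6-hydroxy-4-methylbenzoate F8 as the salicylate. Bu4NF in THF would free the phenol of F8 to give allyl 2-[3-chloro-4-hydroxy-2-methoxy-6-(methoxycarbonyl)phenoxy]-6-hydroxy-4-methylbenzoate F9 and Pd(PPh3)4 with pyrrolidine would convert F9 into 21.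

**Step 5.** Hydrogen abstraction from the electron-poor chlorophenol 6 may be slow, and quinone 7 may be lost by addition of water at its ester-bearing double bond before it is reduced. The fallback is an Elbs persulfate oxidation, which avoids the quinone; it sets out from acid 5 and returns at 8. K2S2O8 in aqueous NaOH should attack the carbon para to the phenoxide oxygen to give 4-chloro-5-hydroxy-3-methoxy-2-(sulfooxy)benzoic acid F10 as its potassium salt. Warm aqueous HCl would hydrolyse the sulfate of F10 to 4-chloro-2,5-dihydroxy-3-methoxybenzoic acid F11 and the conditions of step 4 (MeOH, H2SO4) applied to F11 would give 8.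

**Step 10.** Diene 18 is an allyl silyl ketene acetal, and a (3,3)-sigmatropic shift of the allyl group from oxygen to the central carbon (Ireland–Claisen type) may consume it during isolation or before TiCl4 activates the enone. The fallback replaces the allyl ester by a benzyl ester, which cannot rearrange in this way; it sets out from enone 14 and returns at target 21. Purchased benzyl acetoacetate F12 would be silylated with Me3SiCl and Et3N to give benzyl 3-(trimethylsilyloxy)but-2-enoate F13 and then with LiN(i-Pr)2 and Me3SiCl to give 1-(benzyloxy)-1,3-bis(trimethylsilyloxy)buta-1,3-diene F14 as the diene. The conditions of step 11 applied to 14 and F14 would give benzyl 2-[4-acetoxy-3-chloro-2-methoxy-6-(methoxycarbonyl)phenoxy]-6-hydroxy-4-methylbenzoate F15 as the salicylate. Pyrrolidine in THF would remove the acetate of F15 by aminolysis to give benzyl 2-[3-chloro-4-hydroxy-2-methoxy-6-(methoxycarbonyl)phenoxy]-6-hydroxy-4-methylbenzoate F16 as the phenol. Hydrogenolysis of F16 with H2 (1 atm) over Pd/C (palladium on carbon) in EtOAc without base, stopped at full conversion, would give 21. Benzyl ester cleavage is much faster than hydrodechlorination under these neutral conditions, but the aryl chloride is the reason this is only the fallback.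

**Step 3.** Thiolate may displace the aryl chloride, which lies para to the carboxylate, or remove both methyl groups. The fallback removes both methyl groups on purpose and puts one back; it sets out from acid 4 and returns at phenol 6. BBr3 in CH2Cl2 (−78 °C → rt) would cleave both ethers to give 4-chloro-3,5-dihydroxybenzoic acid F17 as the diol. MeOH with catalytic H2SO4 at reflux would convert F17 into methyl 4-chloro-3,5-dihydroxybenzoate F18 and MeI (1 equiv) with K2CO3 in acetone would methylate one of the two equivalent hydroxyls of F18 to give 6, which is separated from recovered diol and doubly methylated material.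

## Further compounds

F1 | step 11 | methyl 5-(allyloxy)-4-chloro-2-hydroxy-3-methoxybenzoate | COC(=O)c1cc(OCC=C)c(Cl)c(OC)c1O
F2 | step 11 | 2,6-difluoro-4-methylbenzaldehyde (purchased) | Cc1cc(F)c(C=O)c(F)c1
F3 | step 11 | 2-(allyloxy)-6-fluoro-4-methylbenzaldehyde | C=CCOc1cc(C)cc(F)c1C=O
F4 | step 11 | methyl 5-(allyloxy)-2-[3-(allyloxy)-2-formyl-5-methylphenoxy]-4-chloro-3-methoxybenzoate | COC(=O)c1cc(OCC=C)c(Cl)c(OC)c1Oc1cc(C)cc(OCC=C)c1C=O
F5 | step 11 | 2-(allyloxy)-6-[4-(allyloxy)-3-chloro-2-methoxy-6-(methoxycarbonyl)phenoxy]-4-methylbenzoic acid | COC(=O)c1cc(OCC=C)c(Cl)c(OC)c1Oc1cc(C)cc(OCC=C)c1C(=O)O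
F6 | step 8 | methyl 4-chloro-2-hydroxy-3-methoxy-5-(triisopropylsilyloxy)benzoate | COC(=O)c1cc(O[Si](C(C)C)(C(C)C)C(C)C)c(Cl)c(OC)c1O
F7 | step 8 | methyl 4-chloro-2-[(1-chloro-3-oxobut-1-en-1-yl)oxy]-3-methoxy-5-(triisopropylsilyloxy)benzoate | CC(=O)C=C(Cl)Oc1c(OC)c(Cl)c(O[Si](C(C)C)(C(C)C)C(C)C)cc1C(=O)OC
F8 | step 8 | allyl 2-[3-chloro-2-methoxy-6-(methoxycarbonyl)-4-(triisopropylsilyloxy)phenoxy]-6-hydroxy-4-methylbenzoate | C=CCOC(=O)c1c(O)cc(C)cc1Oc1c(OC)c(Cl)c(O[Si](C(C)C)(C(C)C)C(C)C)cc1C(=O)OC
F9 | step 8 | allyl 2-[3-chloro-4-hydroxy-2-methoxy-6-(methoxycarbonyl)phenoxy]-6-hydroxy-4-methylbenzoate | C=CCOC(=O)c1c(O)cc(C)cc1Oc1c(OC)c(Cl)c(O)cc1C(=O)OC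
F10 | step 5 | 4-chloro-5-hydroxy-3-methoxy-2-(sulfooxy)benzoic acid | OC(=O)c1cc(O)c(Cl)c(OC)c1OS(=O)(=O)O
F11 | step 5 | 4-chloro-2,5-dihydroxy-3-methoxybenzoic acid | OC(=O)c1cc(O)c(Cl)c(OC)c1O
F12 | step 10 | benzyl acetoacetate (purchased) | CC(=O)CC(=O)OCc1ccccc1
F13 | step 10 | benzyl 3-(trimethylsilyloxy)but-2-enoate | CC(=CC(=O)OCc1ccccc1)O[Si](C)(C)C
F14 | step 10 | 1-(benzyloxy)-1,3-bis(trimethylsilyloxy)buta-1,3-diene | C=C(O[Si](C)(C)C)C=C(OCc1ccccc1)O[Si](C)(C)C
F15 | step 10 | benzyl 2-[4-acetoxy-3-chloro-2-methoxy-6-(methoxycarbonyl)phenoxy]-6-hydroxy-4-methylbenzoate | O=C(OCc1ccccc1)c1c(O)cc(C)cc1Oc1c(OC)c(Cl)c(OC(C)=O)cc1C(=O)OC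
F16 | step 10 | benzyl 2-[3-chloro-4-hydroxy-2-methoxy-6-(methoxycarbonyl)phenoxy]-6-hydroxy-4-methylbenzoate | O=C(OCc1ccccc1)c1c(O)cc(C)cc1Oc1c(OC)c(Cl)c(O)cc1C(=O)OC
F17 | step 3 | 4-chloro-3,5-dihydroxybenzoic acid | OC(=O)c1cc(O)c(Cl)c(O)c1
F18 | step 3 | methyl 4-chloro-3,5-dihydroxybenzoate | COC(=O)c1cc(O)c(Cl)c(O)c1
A1 | alternative 1 | 2-[2-({[tert-butyl(dimethyl)silyl]oxy}methyl)-5-chloro-6-methoxy-4-(methoxymethoxy)phenoxy]-6-(methoxymethoxy)-4-methylbenzoic acid | COCOc1cc(C)cc(Oc2c(CO[Si](C)(C)C(C)(C)C)cc(OCOC)c(Cl)c2OC)c1C(=O)O
A2 | alternative 1 | 3-(methoxymethoxy)-5-methyl-2-(trimethylsilyl)phenyl trifluoromethanesulfonate | COCOc1cc(C)cc(OS(=O)(=O)C(F)(F)F)c1[Si](C)(C)C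
A3 | alternative 1 | 2-({[tert-butyl(dimethyl)silyl]oxy}methyl)-5-chloro-6-methoxy-4-(methoxymethoxy)phenol | COCOc1cc(CO[Si](C)(C)C(C)(C)C)c(O)c(OC)c1Cl
A4 | alternative 1 | carbon dioxide | O=C=O
A5 | alternative 2 | dimethyl 1-[2-(tert-butoxycarbonyl)-3-(methoxymethoxy)-5-methylphenoxy]-2,4-dioxocyclohexane-1,6-dicarboxylate (diastereomer mixture) | COC(=O)C1CC(=O)CC(=O)C1(Oc1cc(C)cc(OCOC)c1C(=O)OC(C)(C)C)C(=O)OC
A6 | alternative 2 | dimethyl 2-[2-(tert-butoxycarbonyl)-3-(methoxymethoxy)-5-methylphenoxy]malonate | COC(=O)C(Oc1cc(C)cc(OCOC)c1C(=O)OC(C)(C)C)C(=O)OC
A7 | alternative 2 | methyl (E)-4-oxopent-2-enoate | COC(=O)/C=C/C(C)=O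
A8 | alternative 3 | tert-butyl 2-[4-hydroxy-2-methoxy-6-(methoxycarbonyl)-3-(trimethylsilyl)phenoxy]-6-(methoxymethoxy)-4-methylbenzoate | COC(=O)c1cc(O)c([Si](C)(C)C)c(OC)c1Oc1cc(C)cc(OCOC)c1C(=O)OC(C)(C)C
A9 | alternative 3 | tert-butyl 2-{[1-chloro-3-(methoxycarbonyl)-1-oxobut-3-en-2-yl]oxy}-6-(methoxymethoxy)-4-methylbenzoate | COC(=O)C(=C)C(Oc1cc(C)cc(OCOC)c1C(=O)OC(C)(C)C)C(Cl)=O
A10 | alternative 3 | 1-methoxy-2-(trimethylsilyl)ethyne | COC#C[Si](C)(C)C
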